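**Same charge.** Time separates these two flasks: south stops at 6.0 min, north-east at 1.5 min, and their charges agree.

| setting | theta | epsilon | alpha | south | north-east |
|---|---|---|---|---|---|
| left-handed substrate | 0.052 M | 0.052 M | 0.052 M | 0.052 M | 0.052 M |
| right-handed substrate | 0.052 M | 0.052 M | 0.052 M | 0.052 M | 0.052 M |
| solid reagent | 0.052 M | 0.052 M | 0.078 M | 0.0520 M | 0.0520 M |
| protic impurity | 3.6 mM | 5.7 mM | 2.6 mM | 2.60 mM | 2.60 mM |
| free catalyst | 7.8 mM | 7.8 mM | 7.8 mM | 7.8 mM | 7.8 mM |
| remark | run made earlier | run made earlier | run made earlier |  |  |
| time |  |  |  | 6.0 min | 1.5 min |

- theta (time / min: right-handed substrate / %, left-handed substrate / %, left-handed product / %): 2.00: 50.5, 47.4, 3.1; 4.00: 48.8, 39.4, 9.8; 5.00: 50.7, 37.1, 14.5; 8.00: 49.3, 29.8, 23.3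
- epsilon (time / min: right-handed substrate / %, left-handed substrate / %, left-handed product / %): 0.833: 49.3, 47.9, 1.3; 2.50: 49.7, 43.0, 5.1; 5.00: 50.5, 37.5, 12.7; 8.00: 50.7, 27.2, 21.7
- alpha (time / min: right-handed substrate / %, left-handed substrate / %, left-handed product / %): 2.00: 49.0, 45.1, 4.2; 4.00: 51.0, 38.7, 11.5; 5.00: 50.4, 35.9, 14.5; 8.00: 50.7, 24.1, 23.7

(standard deviation of a reading: 1 percentage point)

- free catalyst is single-handed; left-handed substrate and right-handed substrate are mirror images of each other, charged as a racemate, each of them at the stated concentration
- solid, in amounts per volume of the solution: solid reagent
- on the list of suspects stand: coupling partner + free catalyst + left-handed substrate -> free catalyst + left-handed product; coupling partner + free catalyst + right-handed substrate -> free catalyst + right-handed product; solid reagent <-> coupling partner; coupling partner + protic impurity -> quenched reagent; coupling partner + free catalyst -> spent catalyst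
- at the start none of the solid reagent is in solution
- an excess is below zero if the other one leads

- the flask that ends with the higher excess of right-handed substrate over left-handed substrate among what is left of the two, or "neither" when 2 percentage points or less lies between them (south / north-east / neither)
- excess of right-handed substrate over left-handed substrate among what is left of the two at the end, south
- excess of right-handed substrate over left-handed substrate among what is left of the two at the end, north-east

**Bench rule.** In theta the right-handed substrate reads 50.5 % first and 49.3 % last, no trend beyond the 1 percentage point scatter, while the left-handed substrate falls to 29.8 %. You can therefore treat this as a kinetic resolution: the excess is the left-handed product divided by the substrate still there. How fast that product comes is then the question. Between 4.00 min and 8.00 min, theta gains 0.0338 min⁻¹ of the substrates charged, the run rate, product gained per minute once the curve is straight. Traced back to zero product, that line gives a lag of 1.10 min. The three runs read close together at 8.00 min: theta 23.3 %, epsilon 21.7 % and alpha 23.7 %.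

**Its border.** My rule is product = run rate × (time − lag), and it needs a time well beyond the lag. South stands at 5.45 lags, which gives 16.5 % product and an excess of 19.8 %. North-east stands at 1.36 lags, and there the line gives 1.36 %. But epsilon, a recipe with 5.7 mM of protic impurity, reads 1.3 % at 0.833 min, earlier than theta's lag, with a scatter of 1 point, so I do not trust the line this close to the start. Interpolating epsilon's early readings instead gives 2.82 % product and an excess of 2.90 %, uncertain by about the scatter. The gap is 17 points, and the margin is 2 points.

**The forecast.** It names south, with 20.5 % and 2.6 %, close to my figures but not the same, holding that “the excess depends only on how much left-handed substrate has been consumed”.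

**The result.** South ends at 20.5 % and north-east at 2.72 %, so south leads.

    coupling partner + free catalyst + left-handed substrate → free catalyst + left-handed product (k = 23.0 M⁻² s⁻¹)
    coupling partner + free catalyst + right-handed substrate → free catalyst + right-handed product (k = 0.130 M⁻² s⁻¹)
    solid reagent ⇌ coupling partner, rate k3*(cs3 - [coupling partner]) while solid is left; crystals form when [coupling partner] > cs3 (solubility = 49.0 mM, k = 0.00230 s⁻¹)
    coupling partner + protic impurity → quenched reagent (k = 0.810 M⁻¹ s⁻¹)
    coupling partner + free catalyst → spent catalyst (k = 0.120 M⁻¹ s⁻¹)

**Carried forward.** South holds 17.1 % left-handed product against 0.118 % right-handed product at 6.00 min. Now carry the run rate of 0.0338 min⁻¹ forward from north-east's 2.66 % of left-handed product at 1.50 min to 6.0 min: that gives 17.8 % product and an excess of 21.7 %, and the same flask read at 6.0 min stands at 20.5 %.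

(All runs come from a simulation for an exercise, noise included.)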